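Left over in the beta run at 2.50 min, after 35.8% of product and 53.4% of substrate, is a gap of 11 percentage points, so the flask holds some form that the readings don't show.

the same everywhere: second catalyst 2.5 mM
- beta: substrate 0.50 M; reagent 0.45 M; free catalyst 22 mM; run made earlier
- alpha: substrate 0.50 M; reagent 0.45 M; free catalyst 36 mM; run made earlier
- epsilon: substrate 1.1 M; reagent 0.45 M; free catalyst 25 mM; run made earlier
- amber: substrate 1.5 M; reagent 0.450 M; free catalyst 50 mM; time 5.0 min
- ochre: substrate 0.50 M; reagent 0.450 M; free catalyst 25 mM; time 5.0 min

| run | time / min | product / % | substrate / % |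
|---|---|---|---|
| beta | 0.500 | 8.6 | 82.9 |
| beta | 1.00 | 16.1 | 72.2 |
| beta | 1.50 | 22.3 | 66.6 |
| beta | 2.00 | 30.1 | 58.8 |
| beta | 2.50 | 35.8 | 53.4 |
| alpha | 0.200 | 2.0 | 88.9 |
| alpha | 0.417 | 8.3 | 81.9 |
| alpha | 0.667 | 12.0 | 72.2 |
| alpha | 1.33 | 25.5 | 61.6 |
| alpha | 2.50 | 40.4 | 48.4 |
| epsilon | 0.500 | 6.3 | 84.3 |
| epsilon | 1.00 | 10.6 | 74.7 |
| epsilon | 1.50 | 15.9 | 68.0 |
| epsilon | 2.00 | 18.1 | 64.5 |
| epsilon | 2.50 | 22.3 | 62.8 |

(readings scatter by 1 percentage point)

- the numbers in the tables scatter with a standard deviation of 1 points

* which one finishes higher in amount of product, in percent of the substrate charged ("neither" within 2 percentage points) (amber / ochre / neither)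
* amount of product at the end, in percent of the substrate charged, amber
* amount of product at the end, in percent of the substrate charged, ochre

What I watch is the catalyst exponent, the power of [free catalyst] that product follows at a fixed time. Between the beta and alpha runs at 2.50 min it reads 0.245, a reading with the scatter of 1 point in it. So ochre, a small step up from beta in [free catalyst], should hold about 36.9% of product at that time. In amber, [reagent] at 0.450 M is less than [substrate] at 1.5 M, which makes reagent the limiting reagent. If each product takes one reagent, amber stays below 30.0%. Ochre should therefore pass that ceiling before its time is up, and I expect ochre higher. I leave [free catalyst] as charged; the exponent was read between 22 mM and 36 mM, at 0.50 M of substrate.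

The forecast says ochre, with 27% for amber and 58% for ochre, reasoning that “reagent is consumed stoichiometrically”.

The flasks give ochre, with 24.3% for amber and 52.9% for ochre.

    substrate + free catalyst ⇌ free catalyst + open intermediate (K = 0.330, k = 0.316 M⁻¹ s⁻¹)
    second catalyst + open intermediate ⇌ catalyst intermediate (K = 54.7 M⁻¹, k = 207 M⁻¹ s⁻¹)
    reagent + catalyst intermediate → second catalyst + product (k = 2.71 M⁻¹ s⁻¹)
    second catalyst → spent catalyst (k = 0.00947 s⁻¹)

Ochre held 36.3% of product at 2.50 min, against the 36.9% reckoned from the exponent. A neighbour flask like ochre, but charged with 0.015 M of free catalyst, takes the same exponent from ochre's end value and comes to 46.6%. That neighbour ends at 46.3% of product, with 49% of its reagent still there.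

(Readings and results stem from a simulated flask with made-up constants, and the scatter is random.)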